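**Retrosynthetic overview**
1. Feature: ring A is a phloroglucinol unit with oxygens on C5, C7 and C8a. As a 3,5-bis(silyloxy)phenyl ether bound through O1 to C2, it has two equivalent, strongly nucleophilic ortho carbons, and either can become C4a.
2. Ring C (last ring): disconnect C4–C4a by intramolecular Friedel–Crafts acylation of the (S)-2-aryl-3-aryloxypropanoic acid, activated as its mixed trifluoroacetic anhydride.
3. O1–C2 comes from a Mitsunobu etherification and C4 from oxidation, one on each arm of a 2-aryl-1,3-propanediol. C3 is set by lipase desymmetrisation while it is still non-enolisable.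
4. C3–C1′ comes from Pd-catalysed malonate arylation of a 6-bromochromene. The pyran ring comes from a propargyl Claisen/oxa-6π cascade on 4-bromo-2-methoxyphenol.
5. Ring order: rings A and B are bought, the pyran ring forms in step 2, ring C forms in step 13, and step 14 removes all silyl groups.

Key step: step 13

Assumption (sense of the enzyme): porcine pancreatic lipase is taken to act on the pro-R CH2O arm of 2-aryl-1,3-propanediol derivatives, as is usual for this class. Hydrolysis of the diacetate then gives the (S)-monoacetate, whereas acetylation of the diol would esterify the same arm and give the antipode. The configuration of the monoacetate is to be confirmed before the Mitsunobu step.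

TIPS = triisopropylsilyl.

**Step 1**
Reactants: 1 4-bromo-2-methoxyphenol; 2 3-chloro-3-methylbut-1-yne
Product: 3 4-bromo-2-methoxy-1-[(2-methylbut-3-yn-2-yl)oxy]benzene
Conditions: K2CO3, KI (cat.), CuI (cat.), acetone, reflux
Reagents that add atoms: none
Why: Copper-assisted O-propargylation of the phenoxide (Williamson-type etherification) substitutes at the tertiary propargylic carbon rather than eliminating, and the aryl bromide and methyl ether are inert.

**Step 2**
Reactants: 3 4-bromo-2-methoxy-1-[(2-methylbut-3-yn-2-yl)oxy]benzene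
Product: 5 6-bromo-8-methoxy-2,2-dimethyl-2H-chromene, via 4-bromo-2-methoxy-6-(3-methylbuta-1,2-dien-1-yl)phenol 4 (not isolated)
Conditions: N,N-diethylaniline, 185 °C
Reagents that add atoms: none
Why: Aromatic propargyl Claisen rearrangement to the only free ortho carbon gives allenylphenol 4, which closes by 1,5-H shift and oxa-6π electrocyclisation; the methoxy group blocks the other ortho position, so only one regioisomer can form.

**Step 3**
Reactants: 5 6-bromo-8-methoxy-2,2-dimethyl-2H-chromene
Product: 6 6-bromo-2,2-dimethyl-2H-chromen-8-ol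
Conditions: NaSEt (3 equiv), DMF, 120 °C; then 1 M HCl
Reagents that add atoms: none
Why: SN2 demethylation of the aryl methyl ether by thiolate works under basic conditions that spare the acid-sensitive chromene, because the tertiary O1–C2 bond is closed to SN2 attack and the electron-rich aryl bromide does not undergo SNAr.

**Step 4**
Reactants: 6 6-bromo-2,2-dimethyl-2H-chromen-8-ol
Product: 7 6-bromo-2,2-dimethyl-8-(triisopropylsilyloxy)-2H-chromene
Conditions: TIPSCl, imidazole, DMAP (cat.), DMF, rt
Reagents that add atoms: chlorotriisopropylsilane, CC(C)[Si](Cl)(C(C)C)C(C)C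
Why: Standard phenol silylation; the aryl TIPS ether should withstand the phosphate base, hydrides and weak acids of later steps and leaves with fluoride at the end.

**Step 5**
Reactants: 7 6-bromo-2,2-dimethyl-8-(triisopropylsilyloxy)-2H-chromene; 8 diethyl malonate
Product: 9 diethyl 2-[2,2-dimethyl-8-(triisopropylsilyloxy)-2H-chromen-6-yl]malonate
Conditions: Pd2(dba)3 (2 mol %), P(t-Bu)3 (8 mol %), K3PO4, toluene, 80 °C
Reagents that add atoms: none
Why: Palladium-catalysed α-arylation of a malonate enolate, in which the bulky electron-rich phosphine enables oxidative addition of the electron-rich bromide and reductive elimination, while the hindered cyclic cis olefin should not compete in a Heck reaction.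

**Step 6**
Reactants: 9 diethyl 2-[2,2-dimethyl-8-(triisopropylsilyloxy)-2H-chromen-6-yl]malonate
Product: 10 2-[2,2-dimethyl-8-(triisopropylsilyloxy)-2H-chromen-6-yl]propane-1,3-diol (prochiral)
Conditions: LiAlH4 (3 equiv), Et2O, 0 °C to rt; aq. Rochelle salt
Reagents that add atoms: none
Why: LiAlH4 ester reduction is the standard entry to 2-aryl-1,3-propanediols from arylmalonates; excess hydride at low temperature limits loss through the malonate enolate, and the olefin and aryl silyl ether are inert.

**Step 7**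
Reactants: 10 2-[2,2-dimethyl-8-(triisopropylsilyloxy)-2H-chromen-6-yl]propane-1,3-diol
Product: 11 2-[2,2-dimethyl-8-(triisopropylsilyloxy)-2H-chromen-6-yl]propane-1,3-diyl diacetate
Conditions: Ac2O, pyridine, DMAP (cat.), CH2Cl2, rt
Reagents that add atoms: acetic anhydride, CC(=O)OC(C)=O
Why: Exhaustive DMAP-catalysed acetylation of two primary alcohols gives the prochiral substrate for the hydrolytic mode of the enzyme.

**Step 8**
Reactants: 11 2-[2,2-dimethyl-8-(triisopropylsilyloxy)-2H-chromen-6-yl]propane-1,3-diyl diacetate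
Product: 12 (S)-3-hydroxy-2-[2,2-dimethyl-8-(triisopropylsilyloxy)-2H-chromen-6-yl]propyl acetate
Conditions: porcine pancreatic lipase, 0.1 M phosphate buffer (pH 7)/i-Pr2O, rt, stopped shortly after 11 is consumed; used without storage
Reagents that add atoms: none
Why: Lipase desymmetrisation (enantiotopic-group-selective ester hydrolysis) of a 2-aryl-1,3-propanediyl diacetate sets the stereocentre, because the enzyme pocket cleaves the pro-R acetoxymethyl arm and leaves the acetate on the pro-S arm, and further hydrolysis removes the minor enantiomer faster and so should raise the enantiomeric purity.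

**Step 9**
Reactants: 13 phloroglucinol (anhydrous)
Product: 14 3,5-bis(triisopropylsilyloxy)phenol
Conditions: TIPSCl (2.0 equiv), imidazole, DMF, 0 °C to rt; chromatography
Reagents that add atoms: chlorotriisopropylsilane, CC(C)[Si](Cl)(C(C)C)C(C)C
Why: Statistical silylation of the C3-symmetric triol with two equivalents of silyl chloride gives the bis-ether beside mono- and tris-ethers, which differ enough in polarity to be separated and recycled.

**Step 10**
Reactants: 12 (S)-3-hydroxy-2-[2,2-dimethyl-8-(triisopropylsilyloxy)-2H-chromen-6-yl]propyl acetate; 14 3,5-bis(triisopropylsilyloxy)phenol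
Product: 15 (S)-3-[3,5-bis(triisopropylsilyloxy)phenoxy]-2-[2,2-dimethyl-8-(triisopropylsilyloxy)-2H-chromen-6-yl]propyl acetate
Conditions: PPh3, DIAD, toluene, 0 °C to rt
Reagents that add atoms: none
Why: Mitsunobu etherification displaces the alkoxyphosphonium group at the primary CH2 (future C2) with the phenoxide of 14 and forms O1–C2; the stereocentre is not the reacting carbon, and the near-neutral medium suppresses the 1,3-acetyl migration that would racemise 12.

**Step 11**
Reactants: 15 (S)-3-[3,5-bis(triisopropylsilyloxy)phenoxy]-2-[2,2-dimethyl-8-(triisopropylsilyloxy)-2H-chromen-6-yl]propyl acetate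
Product: 16 (R)-3-[3,5-bis(triisopropylsilyloxy)phenoxy]-2-[2,2-dimethyl-8-(triisopropylsilyloxy)-2H-chromen-6-yl]propan-1-ol
Conditions: DIBAL-H (2.5 equiv), CH2Cl2, −78 °C; aq. Rochelle salt
Reagents that add atoms: none
Why: Reductive cleavage of the acetate frees the second arm without the alkoxide/methanol conditions that attack aryl silyl ethers, and the descriptor changes to R only through the CIP ranking, not through any change in geometry.

**Step 12**
Reactants: 16 (R)-3-[3,5-bis(triisopropylsilyloxy)phenoxy]-2-[2,2-dimethyl-8-(triisopropylsilyloxy)-2H-chromen-6-yl]propan-1-ol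
Product: 18 (S)-3-[3,5-bis(triisopropylsilyloxy)phenoxy]-2-[2,2-dimethyl-8-(triisopropylsilyloxy)-2H-chromen-6-yl]propanoic acid, via (S)-3-[3,5-bis(triisopropylsilyloxy)phenoxy]-2-[2,2-dimethyl-8-(triisopropylsilyloxy)-2H-chromen-6-yl]propanal 17 (not isolated)
Conditions: TEMPO (20 mol %), PhI(OAc)2 (2.5 equiv), CH2Cl2/H2O, 0 °C to rt
Reagents that add atoms: water, O
Why: Oxoammonium-catalysed oxidation (TEMPO/PhI(OAc)2) takes the primary alcohol to aldehyde 17, whose hydrate is oxidised on in the same flask; the weakly acidic, base-free medium should keep enolisation and β-elimination of aryloxide from 17 slow, so the configuration is retained.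

**Step 13**
Reactants: 18 (S)-3-[3,5-bis(triisopropylsilyloxy)phenoxy]-2-[2,2-dimethyl-8-(triisopropylsilyloxy)-2H-chromen-6-yl]propanoic acid
Product: 20 (S)-3-[2,2-dimethyl-8-(triisopropylsilyloxy)-2H-chromen-6-yl]-5,7-bis(triisopropylsilyloxy)chroman-4-one, via (S)-3-[3,5-bis(triisopropylsilyloxy)phenoxy]-2-[2,2-dimethyl-8-(triisopropylsilyloxy)-2H-chromen-6-yl]propanoic trifluoroacetic anhydride 19 (not isolated)
Conditions: (CF3CO)2O (1.3 equiv), CH2Cl2 (0.01 M), −20 to 0 °C; poured into cold pH 7 buffer; short neutral silica plug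
Reagents that add atoms: trifluoroacetic anhydride, O=C(OC(=O)C(F)(F)F)C(F)(F)F (its CF3CO unit stands only in 19; none of its atoms remain in 20)
Why: Trifluoroacetic anhydride turns acid 18 into mixed anhydride 19 with trifluoroacetate as leaving group, the acyl carbon (future C4) is attacked by the A-ring carbon ortho to O1 and para to a silyloxy group, and loss of the ring proton from the σ-complex gives C4–C4a (electrophilic aromatic substitution). The closest known reaction type is the intramolecular Friedel–Crafts acylation of 3-aryloxypropanoic acids to chroman-4-ones with TFAA, applied here to a 2-aryl member of the class. Ring C (O1, C2, C3, C4, C4a, C8a) closes in a 6-exo-trig mode at the activated carbonyl carbon. No stereocentre is formed; C3 comes from 18 and should be kept because no base is present (no ketene from 19), the anhydride reacts without a free acylium ion (which could lose CO to the p-alkoxybenzylic cation), and the temperature is low and the contact time short. Regioselectivity needs no control, since the two ortho carbons of the 3,5-bis(silyloxy)phenoxy ring are equivalent and the carbon between the two silyloxy groups cannot reach the acyl carbon. Chemoselectivity over the chromene olefin and over ring trifluoroacetylation rests on the six-membered intramolecular closure onto a threefold oxygen-activated ring, on high dilution, on the small excess of anhydride and on the cold buffer quench, and loss of the 5-O-silyl group here would be harmless because step 14 removes it anyway.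

**Step 14**
Reactants: 20 (S)-3-[2,2-dimethyl-8-(triisopropylsilyloxy)-2H-chromen-6-yl]-5,7-bis(triisopropylsilyloxy)chroman-4-one
Product: 21 (S)-5,7-dihydroxy-3-(8-hydroxy-2,2-dimethyl-2H-chromen-6-yl)chroman-4-one (target)
Conditions: HF·pyridine, pyridine, THF, 0 °C to rt (plastic vessel); pH 6–7 phosphate buffer work-up
Reagents that add atoms: none
Why: Fluoride cleavage of the three aryl silyl ethers is driven by Si–F bond formation, and pyridine-buffered HF stays weakly acidic, so no phenoxide or enolate forms, C3 should not epimerise and the chromene olefin is not protonated.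

**Compound list**
1 | 4-bromo-2-methoxyphenol | COc1cc(Br)ccc1O | starting material
2 | 3-chloro-3-methylbut-1-yne | CC(C)(Cl)C#C | starting material
3 | 4-bromo-2-methoxy-1-[(2-methylbut-3-yn-2-yl)oxy]benzene | COc1cc(Br)ccc1OC(C)(C)C#C | intermediate
4 | 4-bromo-2-methoxy-6-(3-methylbuta-1,2-dien-1-yl)phenol | CC(C)=C=Cc1cc(Br)cc(OC)c1O | intermediate
5 | 6-bromo-8-methoxy-2,2-dimethyl-2H-chromene | CC1(C)C=Cc2cc(Br)cc(OC)c2O1 | intermediate
6 | 6-bromo-2,2-dimethyl-2H-chromen-8-ol | CC1(C)C=Cc2cc(Br)cc(O)c2O1 | intermediate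
7 | 6-bromo-2,2-dimethyl-8-(triisopropylsilyloxy)-2H-chromene | CC1(C)C=Cc2cc(Br)cc(O[Si](C(C)C)(C(C)C)C(C)C)c2O1 | intermediate
8 | diethyl malonate | CCOC(=O)CC(=O)OCC | starting material
9 | diethyl 2-[2,2-dimethyl-8-(TIPS-oxy)-2H-chromen-6-yl]malonate | CC1(C)C=Cc2cc(C(C(=O)OCC)C(=O)OCC)cc(O[Si](C(C)C)(C(C)C)C(C)C)c2O1 | intermediate
10 | 2-[2,2-dimethyl-8-(TIPS-oxy)-2H-chromen-6-yl]propane-1,3-diol | CC1(C)C=Cc2cc(C(CO)CO)cc(O[Si](C(C)C)(C(C)C)C(C)C)c2O1 | intermediate
11 | 2-[2,2-dimethyl-8-(TIPS-oxy)-2H-chromen-6-yl]propane-1,3-diyl diacetate | CC1(C)C=Cc2cc(C(COC(C)=O)COC(C)=O)cc(O[Si](C(C)C)(C(C)C)C(C)C)c2O1 | intermediate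
12 | (S)-3-hydroxy-2-[2,2-dimethyl-8-(TIPS-oxy)-2H-chromen-6-yl]propyl acetate | CC1(C)C=Cc2cc([C@H](COC(C)=O)CO)cc(O[Si](C(C)C)(C(C)C)C(C)C)c2O1 | intermediate
13 | phloroglucinol | Oc1cc(O)cc(O)c1 | starting material
14 | 3,5-bis(TIPS-oxy)phenol | Oc1cc(O[Si](C(C)C)(C(C)C)C(C)C)cc(O[Si](C(C)C)(C(C)C)C(C)C)c1 | intermediate
15 | (S)-3-[3,5-bis(TIPS-oxy)phenoxy]-2-[2,2-dimethyl-8-(TIPS-oxy)-2H-chromen-6-yl]propyl acetate | CC1(C)C=Cc2cc([C@H](COC(C)=O)COc3cc(O[Si](C(C)C)(C(C)C)C(C)C)cc(O[Si](C(C)C)(C(C)C)C(C)C)c3)cc(O[Si](C(C)C)(C(C)C)C(C)C)c2O1 | intermediate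
16 | (R)-3-[3,5-bis(TIPS-oxy)phenoxy]-2-[2,2-dimethyl-8-(TIPS-oxy)-2H-chromen-6-yl]propan-1-ol | CC1(C)C=Cc2cc([C@H](CO)COc3cc(O[Si](C(C)C)(C(C)C)C(C)C)cc(O[Si](C(C)C)(C(C)C)C(C)C)c3)cc(O[Si](C(C)C)(C(C)C)C(C)C)c2O1 | intermediate
17 | (S)-3-[3,5-bis(TIPS-oxy)phenoxy]-2-[2,2-dimethyl-8-(TIPS-oxy)-2H-chromen-6-yl]propanal | CC1(C)C=Cc2cc([C@H](C=O)COc3cc(O[Si](C(C)C)(C(C)C)C(C)C)cc(O[Si](C(C)C)(C(C)C)C(C)C)c3)cc(O[Si](C(C)C)(C(C)C)C(C)C)c2O1 | intermediate
18 | (S)-3-[3,5-bis(TIPS-oxy)phenoxy]-2-[2,2-dimethyl-8-(TIPS-oxy)-2H-chromen-6-yl]propanoic acid | CC1(C)C=Cc2cc([C@H](C(=O)O)COc3cc(O[Si](C(C)C)(C(C)C)C(C)C)cc(O[Si](C(C)C)(C(C)C)C(C)C)c3)cc(O[Si](C(C)C)(C(C)C)C(C)C)c2O1 | intermediate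
19 | mixed anhydride of 18 with trifluoroacetic acid, (S) | CC1(C)C=Cc2cc([C@H](C(=O)OC(=O)C(F)(F)F)COc3cc(O[Si](C(C)C)(C(C)C)C(C)C)cc(O[Si](C(C)C)(C(C)C)C(C)C)c3)cc(O[Si](C(C)C)(C(C)C)C(C)C)c2O1 | intermediate
20 | (S)-3-[2,2-dimethyl-8-(TIPS-oxy)-2H-chromen-6-yl]-5,7-bis(TIPS-oxy)chroman-4-one | CC1(C)C=Cc2cc([C@H]3COc4cc(O[Si](C(C)C)(C(C)C)C(C)C)cc(O[Si](C(C)C)(C(C)C)C(C)C)c4C3=O)cc(O[Si](C(C)C)(C(C)C)C(C)C)c2O1 | intermediate
21 | (S)-5,7-dihydroxy-3-(8-hydroxy-2,2-dimethyl-2H-chromen-6-yl)chroman-4-one | CC1(C)C=Cc2cc([C@H]3COc4cc(O)cc(O)c4C3=O)cc(O)c2O1 | target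

**Total step count:** 14
**Longest linear sequence:** 13 (steps 1–8 and 10–14, from 1)

**Steps most likely to fail**

1. Step 13.
 - What may go wrong: the trifluoroacetic acid released may add to or oligomerise the chromene olefin. Closure may be slowed by the silyloxy group flanking the attacked carbon. C3 may erode by enolisation of the activated acid or of the ketone. Acylium character may lead to loss of CO.
 - Fallback: from 18, 1-chloro-N,N,2-trimethylprop-1-en-1-amine in CH2Cl2 at 0 °C gives, under neutral conditions and without any acid by-product, (S)-3-[3,5-bis(TIPS-oxy)phenoxy]-2-[2,2-dimethyl-8-(TIPS-oxy)-2H-chromen-6-yl]propanoyl chloride F1. Its solution is diluted with 1,1,1,3,3,3-hexafluoropropan-2-ol at 0 °C under a nitrogen sweep. Hydrogen-bond activation of the acyl chloride then drives the same C4–C4a closure without Lewis acid or anhydride. The route is rejoined at 20.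

2. Step 8.
 - What may go wrong: the bulky, lipophilic silyloxychromenyl group may fit the enzyme pocket badly. This would give slow turnover and poor or reversed discrimination of the two enantiotopic arms. Acyl migration in the product would erode the purity further.
 - Fallback: from 10, non-enzymatic desymmetrisation with a dinuclear zinc–ProPhenol catalyst (Et2Zn, ligand, vinyl benzoate, toluene, −15 °C). Both ligand antipodes are available, so the one that benzoylates the pro-S arm is chosen.
 - This gives (S)-3-hydroxy-2-[2,2-dimethyl-8-(TIPS-oxy)-2H-chromen-6-yl]propyl benzoate F2. Mitsunobu etherification with 14 then gives (S)-3-[3,5-bis(TIPS-oxy)phenoxy]-2-[2,2-dimethyl-8-(TIPS-oxy)-2H-chromen-6-yl]propyl benzoate F3. DIBAL-H at −78 °C removes the benzoate, and the route is rejoined at 16.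

3. Step 12.
 - What may go wrong: the transient α-aryl-β-aryloxy aldehyde may enolise, which leads to racemisation and to β-elimination of the aryloxide. The iodine(III) oxidant may also attack the trioxygenated ring.
 - Fallback: a path to the acid that passes through no aldehyde. From 16, an Appel reaction (I2, PPh3, imidazole, CH2Cl2, 0 °C) gives 6-{(S)-1-[3,5-bis(TIPS-oxy)phenoxy]-3-iodopropan-2-yl}-2,2-dimethyl-8-(TIPS-oxy)-2H-chromene F4.
 - Kornblum substitution (NaNO2, DMSO, rt) then gives 6-{(R)-1-[3,5-bis(TIPS-oxy)phenoxy]-3-nitropropan-2-yl}-2,2-dimethyl-8-(TIPS-oxy)-2H-chromene F5.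
 - Addition of acetic acid to the same nitrite/DMSO mixture (35 °C) converts the primary nitroalkane through its nitrolic acid into the carboxylic acid. The neighbouring C–H is never α to a carbonyl group before the acid stage. The route is rejoined at 18.

**Further compounds**
F1 | step 13 | (S)-3-[3,5-bis(TIPS-oxy)phenoxy]-2-[2,2-dimethyl-8-(TIPS-oxy)-2H-chromen-6-yl]propanoyl chloride | CC1(C)C=Cc2cc([C@H](C(=O)Cl)COc3cc(O[Si](C(C)C)(C(C)C)C(C)C)cc(O[Si](C(C)C)(C(C)C)C(C)C)c3)cc(O[Si](C(C)C)(C(C)C)C(C)C)c2O1
F2 | step 8 | (S)-3-hydroxy-2-[2,2-dimethyl-8-(TIPS-oxy)-2H-chromen-6-yl]propyl benzoate | CC1(C)C=Cc2cc([C@H](COC(=O)c3ccccc3)CO)cc(O[Si](C(C)C)(C(C)C)C(C)C)c2O1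
F3 | step 8 | (S)-3-[3,5-bis(TIPS-oxy)phenoxy]-2-[2,2-dimethyl-8-(TIPS-oxy)-2H-chromen-6-yl]propyl benzoate | CC1(C)C=Cc2cc([C@H](COC(=O)c3ccccc3)COc3cc(O[Si](C(C)C)(C(C)C)C(C)C)cc(O[Si](C(C)C)(C(C)C)C(C)C)c3)cc(O[Si](C(C)C)(C(C)C)C(C)C)c2O1
F4 | step 12 | 6-{(S)-1-[3,5-bis(TIPS-oxy)phenoxy]-3-iodopropan-2-yl}-2,2-dimethyl-8-(TIPS-oxy)-2H-chromene | CC1(C)C=Cc2cc([C@H](CI)COc3cc(O[Si](C(C)C)(C(C)C)C(C)C)cc(O[Si](C(C)C)(C(C)C)C(C)C)c3)cc(O[Si](C(C)C)(C(C)C)C(C)C)c2O1
F5 | step 12 | 6-{(R)-1-[3,5-bis(TIPS-oxy)phenoxy]-3-nitropropan-2-yl}-2,2-dimethyl-8-(TIPS-oxy)-2H-chromene | CC1(C)C=Cc2cc([C@H](C[N+](=O)[O-])COc3cc(O[Si](C(C)C)(C(C)C)C(C)C)cc(O[Si](C(C)C)(C(C)C)C(C)C)c3)cc(O[Si](C(C)C)(C(C)C)C(C)C)c2O1
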